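**Plan**

- Retrosynthesis: the seven O‑benzyl groups come off last. Then the C3–C4 bond of flavanone ring C is cut, giving a ring A benzaldehyde whose ortho oxygen (O1) carries a 1‑arylvinyl group (C2=C3, ring B on C2).
- Enabling feature: in ring C, C4 is an aroyl carbon on ring A, C3 is an unsubstituted CH2, and C2 carries only H, O1 and ring B. Ring C is therefore the retron of an intramolecular alkene hydroacylation in which the formyl hydrogen ends on C2.
- Further cuts: the C2=C3 methylene (from the carbonyl of an aryl benzoate), the ester C–O bond between the ring A phenol and the ring B acid, the biaryl C5'–C8'' bond (Suzuki–Miyaura), and the flavone pyranone ring (chalcone).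
- Forward order: the flavone heterocycle is built first on its own branch. Rings A and B are joined as an ester, methylenated, borylated and coupled to the 8‑iodoflavone. Flavanone ring C closes last.
- Stereochemistry: the only stereocentre, C2 (S), is created in the ring closure by a chiral rhodium bisphosphine catalyst and kept by a neutral final deprotection.

Key step: step 16

Assumption: the target SMILES gives no descriptor for the biaryl axis, so the axis is not controlled; only C2 (S) is.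
Assumption: the sense of induction in step 16 cannot be predicted with certainty. The DTBM-SEGPHOS enantiomer that gives the 2S sense is chosen by a pilot run on 2-[(1-phenylethenyl)oxy]benzaldehyde.

**Route**

Step 1
Reactants: 1 2,4,6-trihydroxybenzaldehyde; 2 benzyl bromide
Product: 3 2,4-bis(benzyloxy)-6-hydroxybenzaldehyde
Conditions: BnBr (2.05 equiv), K2CO3, DMF, 0 °C to rt
Reagents that add atoms: benzyl bromide (2), BrCc1ccccc1
Why: Williamson etherification in which the hydroxyl hydrogen-bonded to the formyl group is the least nucleophilic and should stay free after two benzylations.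

Step 2
Reactants: 3 2,4-bis(benzyloxy)-6-hydroxybenzaldehyde
Product: 4 3,5-bis(benzyloxy)-2-(hydroxymethyl)phenol
Conditions: NaBH4, THF/MeOH, 0 °C; pH 7 buffer work-up; used crude
Reagents that add atoms: none
Why: Borohydride reduction of an aryl aldehyde, with neutral work-up and immediate use so that the electron-rich salicyl alcohol does not ionise to an ortho-quinone methide.

Step 3
Reactants: 4 3,5-bis(benzyloxy)-2-(hydroxymethyl)phenol; 5 tert-butyldimethylsilyl chloride
Product: 6 3,5-bis(benzyloxy)-2-{[(tert-butyldimethylsilyl)oxy]methyl}phenol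
Conditions: TBSCl (1.05 equiv), imidazole, CH2Cl2, 0 °C
Reagents that add atoms: tert-butyldimethylsilyl chloride (5), CC(C)(C)[Si](C)(C)Cl
Why: Selective O-silylation, since one equivalent of silyl chloride should take the unhindered primary benzylic hydroxyl before the phenol, as is usual for hydroxybenzyl alcohols; this masks the future formyl carbon against step 7.

Step 4
Reactants: 7 3-bromo-4,5-dihydroxybenzaldehyde; 2 benzyl bromide
Product: 8 3,4-bis(benzyloxy)-5-bromobenzaldehyde
Conditions: BnBr (2.3 equiv), K2CO3, DMF, 60 °C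
Reagents that add atoms: benzyl bromide (2), BrCc1ccccc1
Why: Williamson etherification of both catechol hydroxyls, the aldehyde and aryl bromide being inert to carbonate.

Step 5
Reactants: 8 3,4-bis(benzyloxy)-5-bromobenzaldehyde; 9 sodium chlorite
Product: 10 3,4-bis(benzyloxy)-5-bromobenzoic acid
Conditions: NaClO2, NaH2PO4, 2-methyl-2-butene, t-BuOH/THF/H2O, rt
Reagents that add atoms: sodium chlorite (9), [Na+].[O-]Cl=O
Why: Pinnick oxidation of the aldehyde to the acid, with the alkene scavenging hypochlorite so that the electron-rich ring is not chlorinated.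

Step 6
Reactants: 6 3,5-bis(benzyloxy)-2-{[(tert-butyldimethylsilyl)oxy]methyl}phenol; 10 3,4-bis(benzyloxy)-5-bromobenzoic acid
Product: 11 3,5-bis(benzyloxy)-2-{[(tert-butyldimethylsilyl)oxy]methyl}phenyl 3,4-bis(benzyloxy)-5-bromobenzoate
Conditions: DCC, DMAP (cat.), CH2Cl2, 0 °C to rt
Reagents that add atoms: none
Why: Steglich esterification joins ring A (through the future O1) to the carbon that becomes C2, with the acyl-pyridinium intermediate overcoming the ortho substituent on the phenol.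

Step 7
Reactants: 11 3,5-bis(benzyloxy)-2-{[(tert-butyldimethylsilyl)oxy]methyl}phenyl 3,4-bis(benzyloxy)-5-bromobenzoate; 12 dimethyltitanocene
Product: 13 tert-butyl{[2-({1-[3,4-bis(benzyloxy)-5-bromophenyl]ethenyl}oxy)-4,6-bis(benzyloxy)phenyl]methoxy}dimethylsilane
Conditions: Cp2TiMe2 (3 equiv), toluene/THF, 65 °C, dark; filtration through basic alumina
Reagents that add atoms: dimethyltitanocene (12), [CH3-].[CH3-].[Ti+4].c1cc[cH-]c1.c1cc[cH-]c1
Why: Petasis methylenation, in which thermally formed Cp2Ti=CH2 adds to the ester carbonyl and the oxatitanacyclobutane collapses to the 1-aryl-1-aryloxyethene, a conversion established for aryl benzoates and inert towards aryl bromide, benzyl ethers and silyl ether.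

Step 8
Reactants: 13 tert-butyl{[2-({1-[3,4-bis(benzyloxy)-5-bromophenyl]ethenyl}oxy)-4,6-bis(benzyloxy)phenyl]methoxy}dimethylsilane; 14 bis(pinacolato)diboron
Product: 15 tert-butyl{[2-({1-[3,4-bis(benzyloxy)-5-(4,4,5,5-tetramethyl-1,3,2-dioxaborolan-2-yl)phenyl]ethenyl}oxy)-4,6-bis(benzyloxy)phenyl]methoxy}dimethylsilane
Conditions: B2pin2 (1.2 equiv), PdCl2(dppf) (5 mol %), KOAc, 1,4-dioxane, 85 °C
Reagents that add atoms: bis(pinacolato)diboron (14), CC1(C)OB(OC1(C)C)B1OC(C)(C)C(C)(C)O1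
Why: Miyaura borylation of the aryl bromide under weakly basic acetate conditions, which the base-stable enol ether and silyl ether should survive.

Step 9
Reactants: 16 2',4',6'-trihydroxyacetophenone; 2 benzyl bromide
Product: 17 1-[2,4-bis(benzyloxy)-6-hydroxyphenyl]ethan-1-one
Conditions: BnBr (2.1 equiv), K2CO3, DMF, rt
Reagents that add atoms: benzyl bromide (2), BrCc1ccccc1
Why: Williamson etherification that leaves the ketone-chelated ortho hydroxyl free, as is usual for phloroacetophenone.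

Step 10
Reactants: 17 1-[2,4-bis(benzyloxy)-6-hydroxyphenyl]ethan-1-one; 18 benzyltrimethylammonium dichloroiodate
Product: 19 1-[4,6-bis(benzyloxy)-2-hydroxy-3-iodophenyl]ethan-1-one
Conditions: BnNMe3·ICl2 (1.05 equiv), CaCO3, CH2Cl2/MeOH, rt
Reagents that add atoms: benzyltrimethylammonium dichloroiodate (18), C[N+](C)(C)Cc1ccccc1.Cl[I-]Cl
Why: Electrophilic aromatic iodination, which on 2-hydroxy-4,6-dialkoxyacetophenones is expected to enter ortho to the free chelated phenol and not between the two ethers, placing iodine at the future C8 of the flavone.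

Step 11
Reactants: 19 1-[4,6-bis(benzyloxy)-2-hydroxy-3-iodophenyl]ethan-1-one; 20 4-(benzyloxy)benzaldehyde
Product: 22 (E)-1-[4,6-bis(benzyloxy)-2-hydroxy-3-iodophenyl]-3-[4-(benzyloxy)phenyl]prop-2-en-1-one, via aldol adduct 21 (not isolated)
Conditions: KOH (50% aq.), EtOH/THF, rt; then dilute HCl to pH 5
Reagents that add atoms: none
Why: Claisen–Schmidt condensation (aldol addition, then E1cB dehydration to the conjugated E-enone) between a methyl ketone and a non-enolisable aldehyde.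

Step 12
Reactants: 22 (E)-1-[4,6-bis(benzyloxy)-2-hydroxy-3-iodophenyl]-3-[4-(benzyloxy)phenyl]prop-2-en-1-one
Product: 24 5,7-bis(benzyloxy)-2-[4-(benzyloxy)phenyl]-8-iodo-4H-chromen-4-one, via iodoflavanone 23 (not isolated)
Conditions: I2 (10 mol %), DMSO, 130 °C
Reagents that add atoms: none
Why: Iodine-catalysed oxidative cyclisation of a 2'-hydroxychalcone in DMSO (oxa-Michael closure, α-iodination and loss of HI, with DMSO reoxidising iodide), a standard flavone synthesis that should tolerate the aryl iodide and benzyl ethers while iodine is kept catalytic.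

Step 13
Reactants: 15 tert-butyl{[2-({1-[3,4-bis(benzyloxy)-5-(4,4,5,5-tetramethyl-1,3,2-dioxaborolan-2-yl)phenyl]ethenyl}oxy)-4,6-bis(benzyloxy)phenyl]methoxy}dimethylsilane; 24 5,7-bis(benzyloxy)-2-[4-(benzyloxy)phenyl]-8-iodo-4H-chromen-4-one
Product: 25 5,7-bis(benzyloxy)-2-[4-(benzyloxy)phenyl]-8-{2,3-bis(benzyloxy)-5-[1-({3,5-bis(benzyloxy)-2-[(tert-butyldimethylsilyloxy)methyl]phenyl}oxy)ethenyl]phenyl}-4H-chromen-4-one
Conditions: Pd(OAc)2 (5 mol %), SPhos (10 mol %), K3PO4, toluene/H2O (10:1), 80 °C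
Reagents that add atoms: none
Why: Suzuki–Miyaura coupling with a dialkylbiarylphosphine designed for tri-ortho-substituted biaryls, the iodide sitting on the more hindered partner and the enol ether, silyl ether and flavone being stable to aqueous phosphate.

Step 14
Reactants: 25 5,7-bis(benzyloxy)-2-[4-(benzyloxy)phenyl]-8-{2,3-bis(benzyloxy)-5-[1-({3,5-bis(benzyloxy)-2-[(tert-butyldimethylsilyloxy)methyl]phenyl}oxy)ethenyl]phenyl}-4H-chromen-4-one
Product: 26 5,7-bis(benzyloxy)-2-[4-(benzyloxy)phenyl]-8-{2,3-bis(benzyloxy)-5-[1-({3,5-bis(benzyloxy)-2-(hydroxymethyl)phenyl}oxy)ethenyl]phenyl}-4H-chromen-4-one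
Conditions: Bu4NF (1.2 equiv), THF, 0 °C
Reagents that add atoms: none
Why: Fluoride-induced desilylation under non-acidic conditions, as the acid-labile aryl enol ether requires.

Step 15
Reactants: 26 5,7-bis(benzyloxy)-2-[4-(benzyloxy)phenyl]-8-{2,3-bis(benzyloxy)-5-[1-({3,5-bis(benzyloxy)-2-(hydroxymethyl)phenyl}oxy)ethenyl]phenyl}-4H-chromen-4-one
Product: 27 8-{2,3-bis(benzyloxy)-5-[1-(3,5-bis(benzyloxy)-2-formylphenoxy)ethenyl]phenyl}-5,7-bis(benzyloxy)-2-[4-(benzyloxy)phenyl]-4H-chromen-4-one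
Conditions: MnO2 (activated, excess), CH2Cl2, rt
Reagents that add atoms: none
Why: Heterogeneous MnO2 oxidation of an electron-rich benzylic alcohol to the aldehyde, neutral and without over-oxidation, which should leave the enol ether untouched.

Step 16
Reactants: 27 8-{2,3-bis(benzyloxy)-5-[1-(3,5-bis(benzyloxy)-2-formylphenoxy)ethenyl]phenyl}-5,7-bis(benzyloxy)-2-[4-(benzyloxy)phenyl]-4H-chromen-4-one
Product: 28 (2S)-5,7-bis(benzyloxy)-2-(3,4-bis(benzyloxy)-5-{5,7-bis(benzyloxy)-2-[4-(benzyloxy)phenyl]-4-oxo-4H-chromen-8-yl}phenyl)-2,3-dihydro-4H-chromen-4-one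
Conditions: [Rh(cod)Cl]2 (5 mol %), DTBM-SEGPHOS (10 mol %, enantiomer as required for the 2S flavanone), Na[B(3,5-(CF3)2C6H3)4] (10 mol %), degassed 1,4-dioxane, 60 °C
Reagents that add atoms: none
Why: Proposed new method: oxidative addition of the formyl C–H to the cationic monovalent rhodium bisphosphine complex should give an acyl rhodium hydride held by the neighbouring ether oxygen; the 1,1-disubstituted enol ether then inserts into Rh–H with hydride going to the O- and aryl-bearing carbon (future C2) and rhodium to the terminal CH2, and C–C reductive elimination from the seven-membered acyl–alkyl rhodacycle forms the C3–C4 bond. The closest known reaction type is the rhodium-bisphosphine-catalysed enantioselective endo hydroacylation of ortho-(2-substituted allyl)benzaldehydes to 3-substituted tetralones, of which 27 is the analogue with oxygen in place of the benzylic CH2; an aryl enol ether has not served as the alkene in this reaction. Ring C closes in a 6-endo-trig mode. The single new stereocentre C2 is set when hydride is delivered to one enantiotopic face of the enol ether inside the chiral pocket of the bisphosphine, so the catalyst alone controls it. The step needs 6-endo over 5-exo closure (the latter would give a 2-aryl-2-methylbenzofuran-3-one), which the 1,1-disubstitution secures because the alternative insertion would place rhodium on a fully substituted carbon and require a quaternary centre. It also needs insertion and reductive elimination to outrun decarbonylation, which the chelating ortho oxygen and the non-coordinating counterion support, and the alkene has no allylic hydrogen, so no isomerisation can compete.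

Step 17
Reactants: 28 (2S)-5,7-bis(benzyloxy)-2-(3,4-bis(benzyloxy)-5-{5,7-bis(benzyloxy)-2-[4-(benzyloxy)phenyl]-4-oxo-4H-chromen-8-yl}phenyl)-2,3-dihydro-4H-chromen-4-one
Product: 29 (2S)-2-{3,4-dihydroxy-5-[5,7-dihydroxy-2-(4-hydroxyphenyl)-4-oxo-4H-chromen-8-yl]phenyl}-5,7-dihydroxy-2,3-dihydro-4H-chromen-4-one
Conditions: H2 (1 atm), 10% Pd on carbon, THF/MeOH, rt; reversed-phase purification with 0.1% HCO2H
Reagents that add atoms: none
Why: Catalytic hydrogenolysis of the seven benzyl ethers at ambient pressure should be faster than reduction of the flavone double bond or of the ring C benzylic C–O bond and, being neutral, avoids the base-induced retro-oxa-Michael opening that would racemise C2.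

**Compound list**

1 | 2,4,6-trihydroxybenzaldehyde | O=Cc1c(O)cc(O)cc1O | starting material
2 | benzyl bromide | BrCc1ccccc1 | starting material
3 | 2,4-bis(benzyloxy)-6-hydroxybenzaldehyde | O=Cc1c(O)cc(OCc2ccccc2)cc1OCc1ccccc1 | intermediate
4 | 3,5-bis(benzyloxy)-2-(hydroxymethyl)phenol | OCc1c(O)cc(OCc2ccccc2)cc1OCc1ccccc1 | intermediate
5 | tert-butyldimethylsilyl chloride | CC(C)(C)[Si](C)(C)Cl | starting material
6 | 3,5-bis(benzyloxy)-2-{[(tert-butyldimethylsilyl)oxy]methyl}phenol | CC(C)(C)[Si](C)(C)OCc1c(O)cc(OCc2ccccc2)cc1OCc1ccccc1 | intermediate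
7 | 3-bromo-4,5-dihydroxybenzaldehyde | O=Cc1cc(O)c(O)c(Br)c1 | starting material
8 | 3,4-bis(benzyloxy)-5-bromobenzaldehyde | O=Cc1cc(OCc2ccccc2)c(OCc2ccccc2)c(Br)c1 | intermediate
9 | sodium chlorite | [Na+].[O-]Cl=O | starting material
10 | 3,4-bis(benzyloxy)-5-bromobenzoic acid | OC(=O)c1cc(OCc2ccccc2)c(OCc2ccccc2)c(Br)c1 | intermediate
11 | 3,5-bis(benzyloxy)-2-{[(tert-butyldimethylsilyl)oxy]methyl}phenyl 3,4-bis(benzyloxy)-5-bromobenzoate | CC(C)(C)[Si](C)(C)OCc1c(OC(=O)c2cc(OCc3ccccc3)c(OCc3ccccc3)c(Br)c2)cc(OCc2ccccc2)cc1OCc1ccccc1 | intermediate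
12 | dimethyltitanocene (Cp2TiMe2) | [CH3-].[CH3-].[Ti+4].c1cc[cH-]c1.c1cc[cH-]c1 | starting material
13 | tert-butyl{[2-({1-[3,4-bis(benzyloxy)-5-bromophenyl]ethenyl}oxy)-4,6-bis(benzyloxy)phenyl]methoxy}dimethylsilane | C=C(Oc1cc(OCc2ccccc2)cc(OCc2ccccc2)c1CO[Si](C)(C)C(C)(C)C)c1cc(OCc2ccccc2)c(OCc2ccccc2)c(Br)c1 | intermediate
14 | bis(pinacolato)diboron | CC1(C)OB(OC1(C)C)B1OC(C)(C)C(C)(C)O1 | starting material
15 | tert-butyl{[2-({1-[3,4-bis(benzyloxy)-5-(4,4,5,5-tetramethyl-1,3,2-dioxaborolan-2-yl)phenyl]ethenyl}oxy)-4,6-bis(benzyloxy)phenyl]methoxy}dimethylsilane | C=C(Oc1cc(OCc2ccccc2)cc(OCc2ccccc2)c1CO[Si](C)(C)C(C)(C)C)c1cc(OCc2ccccc2)c(OCc2ccccc2)c(B2OC(C)(C)C(C)(C)O2)c1 | intermediate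
16 | 2',4',6'-trihydroxyacetophenone | CC(=O)c1c(O)cc(O)cc1O | starting material
17 | 1-[2,4-bis(benzyloxy)-6-hydroxyphenyl]ethan-1-one | CC(=O)c1c(O)cc(OCc2ccccc2)cc1OCc1ccccc1 | intermediate
18 | benzyltrimethylammonium dichloroiodate | C[N+](C)(C)Cc1ccccc1.Cl[I-]Cl | starting material
19 | 1-[4,6-bis(benzyloxy)-2-hydroxy-3-iodophenyl]ethan-1-one | CC(=O)c1c(O)c(I)c(OCc2ccccc2)cc1OCc1ccccc1 | intermediate
20 | 4-(benzyloxy)benzaldehyde | O=Cc1ccc(OCc2ccccc2)cc1 | starting material
21 | 1-[4,6-bis(benzyloxy)-2-hydroxy-3-iodophenyl]-3-[4-(benzyloxy)phenyl]-3-hydroxypropan-1-one (racemic aldol adduct, not isolated) | O=C(CC(O)c1ccc(OCc2ccccc2)cc1)c1c(O)c(I)c(OCc2ccccc2)cc1OCc1ccccc1 | intermediate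
22 | (E)-1-[4,6-bis(benzyloxy)-2-hydroxy-3-iodophenyl]-3-[4-(benzyloxy)phenyl]prop-2-en-1-one | O=C(/C=C/c1ccc(OCc2ccccc2)cc1)c1c(O)c(I)c(OCc2ccccc2)cc1OCc1ccccc1 | intermediate
23 | 5,7-bis(benzyloxy)-2-[4-(benzyloxy)phenyl]-8-iodo-2,3-dihydro-4H-chromen-4-one (racemic, not isolated) | O=C1CC(c2ccc(OCc3ccccc3)cc2)Oc2c(I)c(OCc3ccccc3)cc(OCc3ccccc3)c21 | intermediate
24 | 5,7-bis(benzyloxy)-2-[4-(benzyloxy)phenyl]-8-iodo-4H-chromen-4-one | O=c1cc(-c2ccc(OCc3ccccc3)cc2)oc2c(I)c(OCc3ccccc3)cc(OCc3ccccc3)c12 | intermediate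
25 | 5,7-bis(benzyloxy)-2-[4-(benzyloxy)phenyl]-8-{2,3-bis(benzyloxy)-5-[1-({3,5-bis(benzyloxy)-2-[(tert-butyldimethylsilyloxy)methyl]phenyl}oxy)ethenyl]phenyl}-4H-chromen-4-one | C=C(Oc1cc(OCc2ccccc2)cc(OCc2ccccc2)c1CO[Si](C)(C)C(C)(C)C)c1cc(OCc2ccccc2)c(OCc2ccccc2)c(-c2c(OCc3ccccc3)cc(OCc3ccccc3)c3c(=O)cc(-c4ccc(OCc5ccccc5)cc4)oc23)c1 | intermediate
26 | 5,7-bis(benzyloxy)-2-[4-(benzyloxy)phenyl]-8-{2,3-bis(benzyloxy)-5-[1-({3,5-bis(benzyloxy)-2-(hydroxymethyl)phenyl}oxy)ethenyl]phenyl}-4H-chromen-4-one | C=C(Oc1cc(OCc2ccccc2)cc(OCc2ccccc2)c1CO)c1cc(OCc2ccccc2)c(OCc2ccccc2)c(-c2c(OCc3ccccc3)cc(OCc3ccccc3)c3c(=O)cc(-c4ccc(OCc5ccccc5)cc4)oc23)c1 | intermediate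
27 | 8-{2,3-bis(benzyloxy)-5-[1-(3,5-bis(benzyloxy)-2-formylphenoxy)ethenyl]phenyl}-5,7-bis(benzyloxy)-2-[4-(benzyloxy)phenyl]-4H-chromen-4-one | C=C(Oc1cc(OCc2ccccc2)cc(OCc2ccccc2)c1C=O)c1cc(OCc2ccccc2)c(OCc2ccccc2)c(-c2c(OCc3ccccc3)cc(OCc3ccccc3)c3c(=O)cc(-c4ccc(OCc5ccccc5)cc4)oc23)c1 | intermediate
28 | (2S)-5,7-bis(benzyloxy)-2-(3,4-bis(benzyloxy)-5-{5,7-bis(benzyloxy)-2-[4-(benzyloxy)phenyl]-4-oxo-4H-chromen-8-yl}phenyl)-2,3-dihydro-4H-chromen-4-one | O=C1C[C@@H](c2cc(OCc3ccccc3)c(OCc3ccccc3)c(-c3c(OCc4ccccc4)cc(OCc4ccccc4)c4c(=O)cc(-c5ccc(OCc6ccccc6)cc5)oc34)c2)Oc2cc(OCc3ccccc3)cc(OCc3ccccc3)c21 | intermediate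
29 | (2S)-2-{3,4-dihydroxy-5-[5,7-dihydroxy-2-(4-hydroxyphenyl)-4-oxo-4H-chromen-8-yl]phenyl}-5,7-dihydroxy-2,3-dihydro-4H-chromen-4-one | O=C1C[C@@H](c2cc(O)c(O)c(-c3c(O)cc(O)c4c(=O)cc(-c5ccc(O)cc5)oc34)c2)Oc2cc(O)cc(O)c21 | target

**Step count and risks**

Total step count: 17. Longest linear sequence: 11 steps (steps 1, 2, 3, 6, 7, 8, 13, 14, 15, 16, 17).

Steps most likely to fail:

1. Step 16 (Proposed new method). What may go wrong:
   - decarbonylation of the acyl rhodium hydride before the alkene inserts;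
   - β-aryloxide elimination from the alkyl rhodium intermediate;
   - 5-exo closure;
   - weak facial discrimination in the hydride transfer.

   Fallback with known chemistry, closing ring C at O1–C2 instead and resolving. It sets out from 8, which is borylated (B2pin2, PdCl2(dppf), KOAc, dioxane) to 3,4-bis(benzyloxy)-5-(4,4,5,5-tetramethyl-1,3,2-dioxaborolan-2-yl)benzaldehyde F1. Suzuki–Miyaura coupling of F1 with 24 (Pd(OAc)2, SPhos, K3PO4) should give the biaryl aldehyde 3,4-bis(benzyloxy)-5-{5,7-bis(benzyloxy)-2-[4-(benzyloxy)phenyl]-4-oxo-4H-chromen-8-yl}benzaldehyde F2. Claisen–Schmidt condensation of F2 with acetophenone 17 (KOH, EtOH/THF, rt) should give the 2'-hydroxychalcone F3. NaOAc in refluxing EtOH should close it by oxa-Michael addition to the racemic heptabenzyl flavanone F4. Preparative HPLC on a polysaccharide chiral stationary phase separates the enantiomers, and the (2S) one is 28, where the route is rejoined.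

2. Step 13. What may go wrong: slow transmetalation at the doubly ortho-flanked C–I site, so that protodeboronation of the boronate and hydrodeiodination of the flavone win. Fallback with reversed roles of the partners: it sets out from 24, which is borylated (B2pin2, PdCl2(dppf), KOAc, dioxane) to 5,7-bis(benzyloxy)-2-[4-(benzyloxy)phenyl]-8-(4,4,5,5-tetramethyl-1,3,2-dioxaborolan-2-yl)-4H-chromen-4-one F5. F5 is coupled with bromide 13 (Pd(OAc)2, SPhos, K3PO4, toluene/H2O) to come back at 25; step 8 is then not needed.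

3. Step 17. What may go wrong: saturation of the flavone C2''=C3'' bond, or hydrogenolytic opening of the benzylic O1–C2 bond of ring C, before the last benzyl ether is cleaved. Fallback by Lewis-acid dealkylation in place of hydrogenolysis: it sets out from 28, which is treated with BCl3 and pentamethylbenzene (cation scavenger) in CH2Cl2 at −78 °C and quenched with MeOH, and comes back at 29 directly; no new isolated compound arises.

Further compounds
F1 | step 16 | 3,4-bis(benzyloxy)-5-(4,4,5,5-tetramethyl-1,3,2-dioxaborolan-2-yl)benzaldehyde | O=Cc1cc(OCc2ccccc2)c(OCc2ccccc2)c(B2OC(C)(C)C(C)(C)O2)c1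
F2 | step 16 | 3,4-bis(benzyloxy)-5-{5,7-bis(benzyloxy)-2-[4-(benzyloxy)phenyl]-4-oxo-4H-chromen-8-yl}benzaldehyde | O=Cc1cc(OCc2ccccc2)c(OCc2ccccc2)c(-c2c(OCc3ccccc3)cc(OCc3ccccc3)c3c(=O)cc(-c4ccc(OCc5ccccc5)cc4)oc23)c1
F3 | step 16 | (E)-1-[2,4-bis(benzyloxy)-6-hydroxyphenyl]-3-(3,4-bis(benzyloxy)-5-{5,7-bis(benzyloxy)-2-[4-(benzyloxy)phenyl]-4-oxo-4H-chromen-8-yl}phenyl)prop-2-en-1-one | O=C(/C=C/c1cc(OCc2ccccc2)c(OCc2ccccc2)c(-c2c(OCc3ccccc3)cc(OCc3ccccc3)c3c(=O)cc(-c4ccc(OCc5ccccc5)cc4)oc23)c1)c1c(O)cc(OCc2ccccc2)cc1OCc1ccccc1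
F4 | step 16 | racemic 5,7-bis(benzyloxy)-2-(3,4-bis(benzyloxy)-5-{5,7-bis(benzyloxy)-2-[4-(benzyloxy)phenyl]-4-oxo-4H-chromen-8-yl}phenyl)-2,3-dihydro-4H-chromen-4-one | O=C1CC(c2cc(OCc3ccccc3)c(OCc3ccccc3)c(-c3c(OCc4ccccc4)cc(OCc4ccccc4)c4c(=O)cc(-c5ccc(OCc6ccccc6)cc5)oc34)c2)Oc2cc(OCc3ccccc3)cc(OCc3ccccc3)c21
F5 | step 13 | 5,7-bis(benzyloxy)-2-[4-(benzyloxy)phenyl]-8-(4,4,5,5-tetramethyl-1,3,2-dioxaborolan-2-yl)-4H-chromen-4-one | O=c1cc(-c2ccc(OCc3ccccc3)cc2)oc2c(B3OC(C)(C)C(C)(C)O3)c(OCc3ccccc3)cc(OCc3ccccc3)c12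
F0 | step 17 | none | none
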